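**Retrosynthetic overview**
- The tetrahydrofuran is the only ring to be made. It is closed last, by forming one ring C–O bond from acyclic 2,3-bis(3,4-dimethoxybenzyl)butane-1,4-diol.
- That ring closure is also the stereo-defining event. The diol is used as its dl/meso mixture, and an iridium/chiral phosphoric acid hydrogen-borrowing cycloetherification funnels all stereoisomers into the (3R,4R) ether.
- The diol comes from the corresponding 2,3-dibenzylsuccinic acid by hydride reduction.
- The succinic acid comes from two molecules of 3-(3,4-dimethoxyphenyl)propanoic acid by unselective oxidative dianion homocoupling; both arene rings are bought.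

Assumption: the sense of induction of the new step cannot be predicted with certainty; whichever matched TRIP/iridium pair delivers the (3R,4R) ether in a first screen is used (TRIP = 3,3'-bis(2,4,6-triisopropylphenyl)-1,1'-binaphthyl-2,2'-diyl hydrogen phosphate; Ts = 4-methylbenzenesulfonyl).

**Step 1**
Reactants: 1 3-(3,4-dimethoxyphenyl)propanoic acid (two molecules)
Product: 4 rac/meso-2,3-bis(3,4-dimethoxybenzyl)butanedioic acid, via dilithium 3-(3,4-dimethoxyphenyl)prop-1-ene-1,1-diolate 2 (not isolated), via lithium 2-iodo-3-(3,4-dimethoxyphenyl)propanoate 3 (not isolated)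
Conditions: LiN(iPr)2 (2.2 equiv per acid), THF, 0 to 45 °C, 2 h; then I2 (0.5 equiv per acid), THF, −78 °C to rt; aq. HCl work-up
Reagents that add atoms: none
Why: Oxidative homocoupling of a carboxylic acid dianion, in which iodine turns half of enediolate 2 into the α-iodo carboxylate 3 and the remaining 2 alkylates it at carbon to make the C2–C3 bond; both new stereocentres form unselectively (dl/meso), which is acceptable because they are re-set in step 3.

**Step 2**
Reactants: 4 rac/meso-2,3-bis(3,4-dimethoxybenzyl)butanedioic acid
Product: 5 rac/meso-2,3-bis(3,4-dimethoxybenzyl)butane-1,4-diol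
Conditions: LiAlH4 (5 equiv), THF, reflux, 12 h; Fieser work-up
Reagents that add atoms: none
Why: Exhaustive hydride reduction of both carboxylic acids to primary alcohols (LiAlH4 reduction; the aryl methyl ethers are inert), which neither sets nor selects a stereocentre.

**Step 3**
Reactants: 5 rac/meso-2,3-bis(3,4-dimethoxybenzyl)butane-1,4-diol
Product: 8 (3R,4R)-3,4-bis(3,4-dimethoxybenzyl)tetrahydrofuran, via 4-hydroxy-2,3-bis(3,4-dimethoxybenzyl)butanal 6 (not isolated), via (3R,4R)-3,4-bis(3,4-dimethoxybenzyl)tetrahydrofuran-2-ol 7 (not isolated)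
Conditions: (C5Me5)Ir[trans-TsNCHPhCHPhNH] (5 mol %), TRIP (10 mol %; one enantiomer of each catalyst, the pair that furnishes the (3R,4R) ether), 3 Å molecular sieves, toluene (0.05 M), 110 °C, sealed tube under argon, 48 h
Reagents that add atoms: none
Why: Proposed new method: a hydrogen-borrowing dynamic kinetic asymmetric cycloetherification in which the iridium amide reversibly dehydrogenates either CH2OH of 5 to aldehyde 6, whose α-centre epimerises by acid-catalysed enolisation so that the meso and both chiral forms of 5 interconvert, 6 closes to lactol 7 (the ring C–O bond), and the chiral phosphate ionises 7 to an oxocarbenium ion pair that the stored Ir–H reduces fastest for the matched trans-(3R,4R) cation (hydride anti to the adjacent benzyl group, trans cation favoured over cis), giving 8 and water irreversibly and thereby setting both stereocentres; the closest known reaction type is the iridium/chiral phosphoric acid borrowing-hydrogen amination of racemic branched alcohols with dynamic kinetic resolution (C–N), with metal-hydride reductive etherification of aldehydes as the C–O counterpart.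

**Compound list**
1 | 3-(3,4-dimethoxyphenyl)propanoic acid | COc1ccc(CCC(=O)O)cc1OC | starting material
2 | dilithium 3-(3,4-dimethoxyphenyl)prop-1-ene-1,1-diolate (dianion of 1) | COc1ccc(CC=C([O-])[O-])cc1OC.[Li+].[Li+] | intermediate
3 | lithium 2-iodo-3-(3,4-dimethoxyphenyl)propanoate (racemic) | COc1ccc(CC(I)C(=O)[O-])cc1OC.[Li+] | intermediate
4 | rac/meso-2,3-bis(3,4-dimethoxybenzyl)butanedioic acid (mixture of all stereoisomers, so no descriptors) | COc1ccc(CC(C(=O)O)C(C(=O)O)Cc2ccc(OC)c(OC)c2)cc1OC | intermediate
5 | rac/meso-2,3-bis(3,4-dimethoxybenzyl)butane-1,4-diol (mixture of all stereoisomers, so no descriptors) | COc1ccc(CC(CO)C(CO)Cc2ccc(OC)c(OC)c2)cc1OC | intermediate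
6 | 4-hydroxy-2,3-bis(3,4-dimethoxybenzyl)butanal (interconverting stereoisomers, so no descriptors) | COc1ccc(CC(C=O)C(CO)Cc2ccc(OC)c(OC)c2)cc1OC | intermediate
7 | (3R,4R)-3,4-bis(3,4-dimethoxybenzyl)tetrahydrofuran-2-ol (both anomers) | COc1ccc(C[C@H]2C(O)OC[C@@H]2Cc2ccc(OC)c(OC)c2)cc1OC | intermediate
8 | (3R,4R)-3,4-bis(3,4-dimethoxybenzyl)tetrahydrofuran (trans) | COc1ccc(C[C@H]2COC[C@@H]2Cc2ccc(OC)c(OC)c2)cc1OC | target

**Totals**
Total step count: 3. Longest linear sequence: 3 steps (from 1).

**Steps most likely to fail, with fallbacks**

Step 3 (the proposed new method) is the most likely to fail. The foreseeable failure modes are: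
- over-dehydrogenation of lactol 7 to the lactone, or of both alcohols to a furan;
- a stereoretentive acid-only ring closure of 5 that bypasses the redox cycle;
- Friedel–Crafts capture of the oxocarbenium ion by a dimethoxyphenyl ring;
- weak chiral recognition of a dialkyl-substituted α-centre, giving low ee or cis (meso) ether.

The fallback uses known chemistry and moves the stereocontrol to an auxiliary-directed C–C coupling. It sets out from 1, which is coupled with (S)-4-isopropyloxazolidin-2-one (DCC, DMAP, CH2Cl2) to give (S)-3-[3-(3,4-dimethoxyphenyl)propanoyl]-4-isopropyloxazolidin-2-one F1. Oxidative homocoupling of its enolate (LiN(iPr)2, THF, −78 °C; then TiCl4) gives the (2R,3R)-2,3-bis(3,4-dimethoxybenzyl)succinoyl bis-oxazolidinone F2. The (2R,3R) sense follows from the usual facial bias of the (S)-auxiliary enolate. LiBH4 then removes both auxiliaries to give (2R,3R)-2,3-bis(3,4-dimethoxybenzyl)butane-1,4-diol F3. Ordinary acid-catalysed cyclodehydration (cat. TsOH, toluene, 110 °C) closes the ring, and the fallback comes back to the route at 8.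

Step 1 is second. It can fail through incomplete dianion formation or poor solubility of the dilithium salts, or through iodination of the electron-rich ring. The fallback replaces the two-electron dianion/iodine coupling by a one-electron coupling of an ester monoenolate. It sets out from 1, which is esterified (MeOH, cat. H2SO4) to methyl 3-(3,4-dimethoxyphenyl)propanoate F4. Its lithium enolate (LiN(iPr)2, THF, −78 °C) is dimerised with CuBr2 to dimethyl rac/meso-2,3-bis(3,4-dimethoxybenzyl)butanedioate F5. LiAlH4 reduction of F5 bypasses 4 and comes back to the route at 5.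

Step 2 is third. It can stall through insoluble carboxylate–aluminate salts and stop at the lactone level. The fallback changes the substrate class to a neutral, soluble one. It sets out from 4, which is dehydrated with refluxing Ac2O to 3,4-bis(3,4-dimethoxybenzyl)dihydrofuran-2,5-dione F6 (cis/trans mixture). LiAlH4 in THF reduces this anhydride to the diol, and the fallback comes back to the route at 5.

Further compounds
F1 | step 3 | (S)-3-[3-(3,4-dimethoxyphenyl)propanoyl]-4-isopropyloxazolidin-2-one | COc1ccc(CCC(=O)N2[C@@H](C(C)C)COC2=O)cc1OC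
F2 | step 3 | (2R,3R)-2,3-bis(3,4-dimethoxybenzyl)-1,4-bis[(S)-4-isopropyl-2-oxooxazolidin-3-yl]butane-1,4-dione | COc1ccc(C[C@@H](C(=O)N3[C@@H](C(C)C)COC3=O)[C@H](C(=O)N3[C@@H](C(C)C)COC3=O)Cc2ccc(OC)c(OC)c2)cc1OC
F3 | step 3 | (2R,3R)-2,3-bis(3,4-dimethoxybenzyl)butane-1,4-diol | COc1ccc(C[C@@H](CO)[C@H](CO)Cc2ccc(OC)c(OC)c2)cc1OC
F4 | step 1 | methyl 3-(3,4-dimethoxyphenyl)propanoate | COC(=O)CCc1ccc(OC)c(OC)c1
F5 | step 1 | dimethyl rac/meso-2,3-bis(3,4-dimethoxybenzyl)butanedioate | COC(=O)C(Cc1ccc(OC)c(OC)c1)C(Cc1ccc(OC)c(OC)c1)C(=O)OC
F6 | step 2 | 3,4-bis(3,4-dimethoxybenzyl)dihydrofuran-2,5-dione (cis/trans mixture) | COc1ccc(CC2C(=O)OC(=O)C2Cc2ccc(OC)c(OC)c2)cc1OC
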